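The zeta flask makes target faster up to its reading at 1.5 min, at r = 0.00607 M min⁻¹, than between its last two readings, at s = 0.00115 M min⁻¹. The eta flask has the same charge, so our task is to carry the zeta curve on to 42 min.

| flask | starting material | coupling partner | time |
|---|---|---|---|
| zeta | 0.0800 M | 0.200 M |  |
| beta | 0.0480 M | 0.168 M |  |
| epsilon | 0.0800 M | 0.300 M |  |
| gamma | 0.160 M | 0.200 M |  |
| eta | 0.0800 M | 0.200 M | 42 min |

| run | time / min | [target] / M |
|---|---|---|
| zeta run | 0.68 | 0.0039 |
| zeta run | 1.5 | 0.0091 |
| zeta run | 3.4 | 0.0161 |
| zeta run | 7.6 | 0.0291 |
| zeta run | 17 | 0.0399 |
| beta run | 0.68 | 0.0022 |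
| beta run | 1.5 | 0.0042 |
| beta run | 3.4 | 0.0094 |
| beta run | 7.6 | 0.0158 |
| beta run | 17 | 0.0238 |
| epsilon run | 0.68 | 0.0066 |
| epsilon run | 1.5 | 0.0142 |
| epsilon run | 3.4 | 0.0258 |
| epsilon run | 7.6 | 0.0391 |
| epsilon run | 17 | 0.0421 |
| gamma run | 0.68 | 0.0055 |
| gamma run | 1.5 | 0.0114 |
| gamma run | 3.4 | 0.0230 |
| gamma run | 7.6 | 0.0420 |
| gamma run | 17 | 0.0650 |

(each reading ± 4 × 10⁻⁴ M)

- the exponent of [coupling partner] in the starting rate at the charge of the zeta run (at the point where two percent of the starting material have become target)
- the exponent of [starting material] in the starting rate at the charge of the zeta run (at the point where two percent of the starting material have become target) (one fixed amount of target, the same in the runs compared)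
- target in the eta run at 42 min, as a share of the starting material charged

- Overall: starting material + coupling partner -> target.
- Constant volume, constant temperature.
- A reading of a species includes what of it is bound.
- An order is taken over about fifteen percent of the charge, up and down.

The early readings also compare the flasks. By 1.5 min, the epsilon flask, with more coupling partner, has made 1.56 times the target of the zeta flask, and the gamma flask, with twice the starting material, has made 1.25 times it.

We treat the fading in the zeta flask as a first-order lag, taking r as the rate at the start and s as standing at the middle of its interval, t = 12.3 min. Then τ = t/ln(r/s) = 7.39 min is our fade time, the time constant of the shrinking rate of making. A rate fading this way adds up to rτ = 0.0448 M, our first answer. Put back into the curve, it gives 0.0403 M at 17 min, against a reading of 0.0399 M. So we go round again from that reading: the rate left there, times τ, adds 0.00450 M, which makes 0.0444 M. That is 55.5 % of the starting material, the limiting reagent here. By 42 min, hardly any of the rate remains on this reckoning.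

The weak link is the assumption that what is made stays made. The same rule on the epsilon flask gives τ = 3.63 min and a total of 0.0343 M, yet that flask reads 0.0421 M. Its late slope has sunk too sharply for one exponential, and a net slope could sink like that if target were being taken away. We therefore hold our figure as leaning high.

The forecast, reached by another route, says 57 % (range 52 % to 64 %), 1.5 percentage points above ours, with orders 1.1 in coupling partner and 0.7 in starting material. Of the fading it says: “It looks like catalyst loss, faster at high partner”.

The eta flask gives 45.4 %, with orders 1.5 in coupling partner and 0.66 in starting material.

    starting material + coupling partner → target (0.1866 L mol⁻¹ min⁻¹)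
    starting material + 2 coupling partner → target + coupling partner (7.800 L² mol⁻² min⁻¹)
    starting material + coupling partner ⇌ idle substrate-reagent adduct, settled at all times (11.60 L mol⁻¹)
    target + coupling partner → side product (0.2172 L mol⁻¹ min⁻¹)

That is 0.0363 M of target, less than the 0.0399 M read at 17 min in the zeta flask of the same charge, and the scheme holds a step from target and coupling partner to side product, with k3 = 0.217 L mol⁻¹ min⁻¹. Reckoned the same way, the gamma flask has a longer fade time than the zeta flask's 7.39 min, namely 10.9 min. That puts a quarter of its charge at 7.20 min, and the gamma flask reached that quarter at 6.93 min.

(The readings come from a simulation for substances that don't exist, and the scatter is random.)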